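**Plan**

1. Atom numbers follow the germacrane skeleton of the target: C1 ketone, C2=C3 with the ether oxygen joining C3 to C10 (the 3(2H)-furanone ring), C4=C5 (Z), γ-lactone O–C6–C7–C11–C12, angelate on C8.
2. Last cut: the C3–C4 single bond of the O–C3(=C2)–C4=C5 dienone. C3 is the free β-carbon (enol-ether C–H) of the furanone and C4 the iodine-bearing carbon of a (Z)-alkenyl iodide. One intramolecular Heck alkenylation on the preformed five-membered ring therefore closes the ten-membered carbocycle and the nine-membered oxacycle of the 11-oxabicyclo[6.2.1]undecane together.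
3. Earlier cuts: C8–O (angelate), O–C12 (lactone), C6–C7 (aldol), C7–C8 (thioester + alkylzinc), C2–C3/O–C3 (furanone from a methyl ketone and one carbon), C9–C10 (aldol to 2,3-butanedione).
4. Forward order: furanone ring, C7–C12 chain, aldol with (Z)-3-iodobut-2-enal, reduction and γ-lactone, angelate, then the bridged macrobicycle in the last step.
5. Stereochemistry: C10 from a copper–bis(oxazoline)-catalysed aldol; C11 from methyl (S)-3-hydroxy-2-methylpropanoate; C6 and C7 from a reagent-controlled syn boron aldol; C8 from hydroxyl-directed 1,3-anti reduction; 4Z from trans-hydroalumination/iodination of but-2-yn-1-ol, retained in the Heck step; angelate geometry from angelic acid.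

Key step: step 11

Remark 1 (step 2): the copper–bis(oxazoline) catalyst is assumed to show toward 2,3-butanedione the facial sense it shows toward pyruvate esters ((S,S)-ligand gives the S carbinol), so the (R,R)-ligand is specified.
Remark 2 (step 8): the Z-enolate made with (−)-Ipc2BOTf is assumed to be the one that attacks the Si face of aldehyde 16; if the sense is the reverse, the enantiomeric boron reagent is required.

**Step 1**
Reactants: 1 S-ethyl ethanethioate
Product: 3 1-(ethylsulfanyl)-1-[(trimethylsilyl)oxy]ethene, via lithium thioenolate 2 (not isolated)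
Conditions: LiN(i-Pr)2, THF, −78 °C; then Me3SiCl, −78 → 0 °C
Reagents that add atoms: chlorotrimethylsilane, C[Si](C)(C)Cl
Why: Kinetic deprotonation of the thioester and O-silylation of the lithium enolate is the standard preparation of the silyl ketene thioacetal needed for a Mukaiyama aldol (enolate silylation).

**Step 2**
Reactants: 3 1-(ethylsulfanyl)-1-[(trimethylsilyl)oxy]ethene; 4 2,3-butanedione
Product: 5 S-ethyl (3R)-3-methyl-4-oxo-3-[(trimethylsilyl)oxy]pentanethioate
Conditions: [Cu((R,R)-t-Bu-box)](OTf)2 (10 mol %, from Cu(OTf)2 and 2,2'-(propane-2,2-diyl)bis[(4R)-4-tert-butyl-4,5-dihydro-1,3-oxazole]), THF, −78 °C; non-aqueous work-up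
Reagents that add atoms: none
Why: Catalytic enantioselective Mukaiyama aldol in which the 1,2-diketone chelates divalent copper through both carbonyl oxygens, a tert-butyl group of the ligand blocks one face and the ketene acetal attacks the open face with silyl transfer, which should set the quaternary carbinol carbon (C10) as R; the diketone is symmetric, so there is no regiochemical question.

**Step 3**
Reactants: 5 S-ethyl (3R)-3-methyl-4-oxo-3-[(trimethylsilyl)oxy]pentanethioate
Product: 8 S-ethyl 2-[(2R)-2-methyl-3-oxo-2,3-dihydrofuran-2-yl]ethanethioate, via silyl enaminone 6 (not isolated), via hydroxy enaminone 7 (not isolated)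
Conditions: Me2NCH(OMe)2, toluene, 75 °C; then CF3CO2H, wet CH2Cl2, 0 → 23 °C
Reagents that add atoms: N,N-dimethylformamide dimethyl acetal, COC(OC)N(C)C
Why: Condensation of the methyl ketone with the amide acetal gives the vinylogous amide, and acid then removes the silyl group and lets the tertiary hydroxyl add to the iminium carbon and expel dimethylamine (the classical 3(2H)-furanone synthesis by conjugate addition–elimination); no free amine is present while the thioester is heated and C10 is not touched.

**Step 4**
Reactants: 9 methyl (2S)-3-hydroxy-2-methylpropanoate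
Product: 10 methyl (2R)-3-iodo-2-methylpropanoate
Conditions: I2, PPh3, imidazole, CH2Cl2, 0 → 23 °C
Reagents that add atoms: iodine, [I][I]
Why: Appel-type iodination of the primary alcohol leaves the α-stereocentre untouched (the descriptor changes from S to R only because CH2I outranks the ester).

**Step 5**
Reactants: 8 S-ethyl 2-[(2R)-2-methyl-3-oxo-2,3-dihydrofuran-2-yl]ethanethioate; 10 methyl (2R)-3-iodo-2-methylpropanoate
Product: 12 methyl (2S)-2-methyl-5-[(2R)-2-methyl-3-oxo-2,3-dihydrofuran-2-yl]-4-oxopentanoate, via organozinc iodide 11 (not isolated)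
Conditions: Zn dust (activated with BrCH2CH2Br and Me3SiCl), THF, 35 °C; then 8, PdCl2(PPh3)2 (5 mol %), toluene, 23 °C
Reagents that add atoms: none
Why: Fukuyama coupling, in which zerovalent palladium inserts into the acyl–sulfur bond, the β-ester alkylzinc transmetalates and reductive elimination gives the ketone without over-addition; the ester, the furanone and both stereocentres are inert to the organozinc.

**Step 6**
Reactants: 13 but-2-yn-1-ol
Product: 15 (2Z)-3-iodobut-2-en-1-ol, via alkenylalanate 14 (not isolated)
Conditions: NaAlH2(OCH2CH2OMe)2, THF, 0 → 23 °C; then I2, THF, −78 °C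
Reagents that add atoms: iodine, [I][I]
Why: Hydroxyl-directed trans-hydroalumination of the propargylic alcohol places aluminium on C3 in a five-membered alanate, and iodinolysis with retention gives the (Z)-3-iodo allylic alcohol, which fixes the later 4Z geometry.

**Step 7**
Reactants: 15 (2Z)-3-iodobut-2-en-1-ol
Product: 16 (2Z)-3-iodobut-2-enal
Conditions: MnO2 (activated, excess), CH2Cl2, 23 °C, dark
Reagents that add atoms: none
Why: Allylic oxidation with MnO2 is neutral and heterogeneous, so the enal should form without Z to E isomerisation.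

**Step 8**
Reactants: 12 methyl (2S)-2-methyl-5-[(2R)-2-methyl-3-oxo-2,3-dihydrofuran-2-yl]-4-oxopentanoate; 16 (2Z)-3-iodobut-2-enal
Product: 18 methyl (2S,3S)-3-[(1S,2Z)-1-hydroxy-3-iodobut-2-en-1-yl]-2-methyl-5-[(2R)-2-methyl-3-oxo-2,3-dihydrofuran-2-yl]-4-oxopentanoate, via boron enolate 17 (not isolated)
Conditions: (−)-Ipc2BOTf (diisopinocampheylboron triflate from (+)-α-pinene), i-Pr2NEt, CH2Cl2, −78 °C; then 16, −78 → −20 °C; then pH 7 buffer, MeOH, 30% H2O2, 0 °C
Reagents that add atoms: none
Why: Boron-mediated aldol in which the bulky boron triflate enolises the less hindered C7 methylene (not the neopentyl C9 position) to the Z-enolate, the chair transition state gives the 6,7-syn adduct and the isopinocampheyl ligands select the aldehyde face, setting C6 and C7 (see remark 2).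

**Step 9**
Reactants: 18 methyl (2S,3S)-3-[(1S,2Z)-1-hydroxy-3-iodobut-2-en-1-yl]-2-methyl-5-[(2R)-2-methyl-3-oxo-2,3-dihydrofuran-2-yl]-4-oxopentanoate
Product: 20 (3S,4R,5S)-4-{(1R)-1-hydroxy-2-[(2R)-2-methyl-3-oxo-2,3-dihydrofuran-2-yl]ethyl}-5-[(1Z)-2-iodoprop-1-en-1-yl]-3-methyloxolan-2-one, via anti-diol ester 19 (not isolated)
Conditions: Me4NBH(OAc)3, MeCN/AcOH 1:1, −30 °C; then PPTS (cat.), toluene, 50 °C
Reagents that add atoms: none
Why: Evans–Saksena reduction, in which the C6 hydroxyl binds boron and delivers hydride internally to give the 1,3-anti diol (sets C8 as R), followed by acid-equilibrated lactonisation through O6, the only closure that puts all three ring substituents trans (closure through O8 would give a cis-disubstituted lactone).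

**Step 10**
Reactants: 20 (3S,4R,5S)-4-{(1R)-1-hydroxy-2-[(2R)-2-methyl-3-oxo-2,3-dihydrofuran-2-yl]ethyl}-5-[(1Z)-2-iodoprop-1-en-1-yl]-3-methyloxolan-2-one; 21 angelic acid [(2Z)-2-methylbut-2-enoic acid]
Product: 23 (1R)-1-[(2S,3R,4S)-2-[(1Z)-2-iodoprop-1-en-1-yl]-4-methyl-5-oxooxolan-3-yl]-2-[(2R)-2-methyl-3-oxo-2,3-dihydrofuran-2-yl]ethyl (2Z)-2-methylbut-2-enoate, via mixed anhydride 22 (not isolated)
Conditions: 21, 2,4,6-Cl3C6H2COCl, Et3N, toluene, 23 °C; then 20, DMAP, toluene, 23 → 60 °C
Reagents that add atoms: none
Why: Yamaguchi esterification through the mixed anhydride acylates the hindered secondary alcohol with retention at C8 and is the usual way to transfer an angeloyl group without isomerisation to the tiglate.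

**Step 11**
Reactants: 23 (1R)-1-[(2S,3R,4S)-2-[(1Z)-2-iodoprop-1-en-1-yl]-4-methyl-5-oxooxolan-3-yl]-2-[(2R)-2-methyl-3-oxo-2,3-dihydrofuran-2-yl]ethyl (2Z)-2-methylbut-2-enoate
Product: 24 (6R,7R,8R,10R,11S)-8-[(2Z)-2-methylbut-2-enoyloxy]-3,10-epoxy-1-oxogermacra-2,4(Z)-dien-12,6-olide (target)
Conditions: Pd(OAc)2 (20 mol %), PPh3 (40 mol %), Ag2CO3 (2 equiv), MeCN, 70 °C, 0.002 M, slow addition of 23
Reagents that add atoms: none
Why: Zerovalent palladium, formed in situ, adds oxidatively to the carbon–iodine bond at C4, silver carbonate removes iodide to give a cationic (Z)-alkenylpalladium species, and the furanone C2=C3 bond inserts so that the alkenyl group goes to C3 and palladium to C2 as a palladium enolate. The closest known reaction type is the intramolecular Mizoroki–Heck alkenylation of cyclic enones and β-alkoxy acrylates, where the only β-hydrogen (on C3) lies anti to palladium and is reached after the C-bound enolate epimerises through its O-bound form before β-hydride elimination restores C2=C3. The one new bond closes two rings at once: the ten-membered carbocycle C1–C10 (endo-trig with respect to C2=C3) and the nine-membered oxacycle O, C3–C10 (exo-trig), which completes the 11-oxabicyclo[6.2.1]undecane. No stereocentre is created; the 4Z geometry comes from the alkenyl iodide with retention and the 2E relationship is enforced by the five-membered ring. The step needs bond formation at C3 and not at C2, which the push–pull polarisation of the furanone should secure, because C3 is both the enone β-carbon and the oxygen-bearing enol-ether carbon and only attack there gives a stabilised enolate. It also needs ring closure to outrun oligomerisation (high dilution) and the angelate, the allylic lactone and C11 to survive, which the base-poor, silver-buffered conditions are chosen to allow.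

**Compound list**

1 | S-ethyl ethanethioate | CCSC(C)=O | starting material
2 | lithium 1-(ethylsulfanyl)ethenolate | C=C(O[Li])SCC | intermediate
3 | 1-(ethylsulfanyl)-1-[(trimethylsilyl)oxy]ethene | C=C(O[Si](C)(C)C)SCC | intermediate
4 | 2,3-butanedione | CC(=O)C(C)=O | starting material
5 | S-ethyl (3R)-3-methyl-4-oxo-3-[(trimethylsilyl)oxy]pentanethioate | CCSC(=O)C[C@@](C)(O[Si](C)(C)C)C(C)=O | intermediate
6 | S-ethyl (3R,5E)-6-(dimethylamino)-3-methyl-4-oxo-3-[(trimethylsilyl)oxy]hex-5-enethioate | CCSC(=O)C[C@@](C)(O[Si](C)(C)C)C(=O)/C=C/N(C)C | intermediate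
7 | S-ethyl (3R,5E)-6-(dimethylamino)-3-hydroxy-3-methyl-4-oxohex-5-enethioate | CCSC(=O)C[C@@](C)(O)C(=O)/C=C/N(C)C | intermediate
8 | S-ethyl 2-[(2R)-2-methyl-3-oxo-2,3-dihydrofuran-2-yl]ethanethioate | CCSC(=O)C[C@@]1(C)OC=CC1=O | intermediate
9 | methyl (2S)-3-hydroxy-2-methylpropanoate | COC(=O)[C@@H](C)CO | starting material
10 | methyl (2R)-3-iodo-2-methylpropanoate | COC(=O)[C@@H](C)CI | intermediate
11 | [(2R)-3-methoxy-2-methyl-3-oxopropyl]zinc iodide | COC(=O)[C@@H](C)C[Zn]I | intermediate
12 | methyl (2S)-2-methyl-5-[(2R)-2-methyl-3-oxo-2,3-dihydrofuran-2-yl]-4-oxopentanoate | COC(=O)[C@@H](C)CC(=O)C[C@@]1(C)OC=CC1=O | intermediate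
13 | but-2-yn-1-ol | CC#CCO | starting material
14 | sodium 2,2-bis(2-methoxyethoxy)-3-methyl-2,5-dihydro-1,2-oxaluminol-2-uide (cyclic alkenylalanate) | CC1=CCO[Al-]1(OCCOC)OCCOC.[Na+] | intermediate
15 | (2Z)-3-iodobut-2-en-1-ol | OC/C=C(/C)I | intermediate
16 | (2Z)-3-iodobut-2-enal | O=C/C=C(/C)I | intermediate
17 | (Z)-diisopinocampheylboron enolate of 12 (boron on the C8 oxygen, C7=C8) | COC(=O)[C@@H](C)/C=C(/C[C@@]1(C)OC=CC1=O)OB([C@@H]2C[C@@H]3C[C@H]([C@H]2C)C3(C)C)[C@@H]2C[C@@H]3C[C@H]([C@H]2C)C3(C)C | intermediate
18 | methyl (2S,3S)-3-[(1S,2Z)-1-hydroxy-3-iodobut-2-en-1-yl]-2-methyl-5-[(2R)-2-methyl-3-oxo-2,3-dihydrofuran-2-yl]-4-oxopentanoate | COC(=O)[C@@H](C)[C@@H]([C@H](O)/C=C(/C)I)C(=O)C[C@@]1(C)OC=CC1=O | intermediate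
19 | methyl (2S,3R,4R)-4-hydroxy-3-[(1S,2Z)-1-hydroxy-3-iodobut-2-en-1-yl]-2-methyl-5-[(2R)-2-methyl-3-oxo-2,3-dihydrofuran-2-yl]pentanoate | COC(=O)[C@@H](C)[C@@H]([C@H](O)/C=C(/C)I)[C@H](O)C[C@@]1(C)OC=CC1=O | intermediate
20 | (3S,4R,5S)-4-{(1R)-1-hydroxy-2-[(2R)-2-methyl-3-oxo-2,3-dihydrofuran-2-yl]ethyl}-5-[(1Z)-2-iodoprop-1-en-1-yl]-3-methyloxolan-2-one | O[C@H](C[C@@]1(C)OC=CC1=O)[C@H]2[C@H](C)C(=O)O[C@@H]2/C=C(/C)I | intermediate
21 | angelic acid, (2Z)-2-methylbut-2-enoic acid | C/C=C(/C)C(=O)O | starting material
22 | (2Z)-2-methylbut-2-enoic 2,4,6-trichlorobenzoic anhydride | C/C=C(/C)C(=O)OC(=O)c1c(Cl)cc(Cl)cc1Cl | intermediate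
23 | (1R)-1-[(2S,3R,4S)-2-[(1Z)-2-iodoprop-1-en-1-yl]-4-methyl-5-oxooxolan-3-yl]-2-[(2R)-2-methyl-3-oxo-2,3-dihydrofuran-2-yl]ethyl (2Z)-2-methylbut-2-enoate | C/C=C(/C)C(=O)O[C@H](C[C@@]1(C)OC=CC1=O)[C@H]2[C@H](C)C(=O)O[C@@H]2/C=C(/C)I | intermediate
24 | (6R,7R,8R,10R,11S)-8-[(2Z)-2-methylbut-2-enoyloxy]-3,10-epoxy-1-oxogermacra-2,4(Z)-dien-12,6-olide | C/C=C(/C)C(=O)O[C@@H]1C[C@@]2(C)OC(=CC2=O)/C(C)=C\[C@H]2OC(=O)[C@@H](C)[C@@H]21 | target

**Count**

Total steps: 11. Longest linear sequence: 8 steps (steps 1, 2, 3, 5, 8, 9, 10, 11).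

**Steps most likely to fail**

1. Step 11 (Heck ring closure). After insertion the palladium enolate has no syn β-hydrogen, so turnover depends on enolate epimerisation and may stall, with protonation of the enolate or intermolecular coupling taking over during the slow nine-membered closure; ionisation of the allylic lactone oxygen by zerovalent palladium is a further drain. Fallback, from 23 back to 24: the bond formation is separated from the re-formation of the furanone alkene. Reductive cyclisation of 23 (Pd(OAc)2, PPh3, HCO2Na, Bu4NCl, DMF, 80 °C, high dilution) lets formate intercept the palladium enolate and should give the 2,3-dihydro bicyclic ketone F1, in which C3 is sp3 and the ring is less strained. Dehydrogenation of the ketone with IBX (DMSO/fluorobenzene, 70 °C) can only introduce C2=C3, because C10 is quaternary, and should return 24.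

2. Step 8 (boron aldol). Facial discrimination may be poor if the boron ligands and the stereocentres already in 12 oppose each other, and enolisation toward C9 would be followed by β-elimination of the furanone oxygen. Fallback, from 12 back to 18: stereocontrol is moved from the enolate to a chiral Lewis acid on the aldehyde. Ketone 12 is converted to its trimethylsilyl enol ether F2 (Me3SiOTf, Et3N, CH2Cl2, −78 °C; the C7 regioisomer is expected on steric grounds and an E/Z mixture is acceptable). A Mukaiyama aldol of F2 with 16, catalysed by a tartaric-acid-derived (acyloxy)borane (from mono-(2,6-diisopropoxybenzoyl)tartaric acid and BH3·THF, 20 mol %, EtCN, −78 °C; then 1 M HCl), is syn-selective through an open transition state whatever the enol silane geometry and should give 18.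

3. Step 9 (directed reduction and lactonisation). Lactonisation may take place through the C8 hydroxyl in competition with O6, or 18 may lactonise before the reduction, which removes the directing hydroxyl and erodes selectivity at C8. Fallback, from 18 back to 20: the order is reversed. Mild acid (PPTS, CH2Cl2, 23 °C) closes the lactone while only the C6 hydroxyl exists, giving the keto lactone F3. The C8 ketone is then reduced under reagent control by Corey–Bakshi–Shibata reduction ((S)-2-methyl-CBS-oxazaborolidine, 20 mol %, catecholborane, toluene, −78 °C), with the lactone ring carbon as the large substituent, to give 20.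

**Further compounds**

F1 | step 11 | 2,3-dihydro derivative of 24 (C2–C3 saturated, C3 configuration not defined) | C/C=C(/C)C(=O)O[C@@H]1C[C@@]2(C)OC(CC2=O)/C(C)=C\[C@H]2OC(=O)[C@@H](C)[C@@H]21
F2 | step 8 | methyl (2S)-2-methyl-5-[(2R)-2-methyl-3-oxo-2,3-dihydrofuran-2-yl]-4-[(trimethylsilyl)oxy]pent-3-enoate | COC(=O)[C@@H](C)C=C(C[C@@]1(C)OC=CC1=O)O[Si](C)(C)C
F3 | step 9 | (3S,4S,5S)-5-[(1Z)-2-iodoprop-1-en-1-yl]-3-methyl-4-{[(2R)-2-methyl-3-oxo-2,3-dihydrofuran-2-yl]acetyl}oxolan-2-one | O=C(C[C@@]1(C)OC=CC1=O)[C@H]2[C@H](C)C(=O)O[C@@H]2/C=C(/C)I
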